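The runs stem from a simulated flask on assumed constants; noise was put on by code.

Set the flask on a clock read from its rate of making target, not on its yield.

| setting | spring | dawn | summer | east | north-west |
|---|---|---|---|---|---|
| substrate | 0.50 M | 0.75 M | 1 M | 1.0 M | 1.0 M |
| first nucleophile | 0.70 M | 0.70 M | 0.70 M | 0.700 M | 0.700 M |
| second nucleophile | 1.8 M | 1.8 M | 2.7 M | 1.80 M | 1.80 M |
| protic impurity | 0.30 M | 0.30 M | 0.30 M | 0.300 M | 0.300 M |
| temperature | 70 °C | 82 °C | 70 °C | 75 °C | 90 °C |
| remark | run made earlier | run made earlier | run made earlier |  |  |
| time |  |  |  | 30 h | 30 h |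

- spring (time / h: target / %): 2.50: 9.3; 5.00: 15.0; 8.00: 18.9; 10.0: 23.2; 12.0: 24.4; 15.0: 27.8; 20.0: 31.0
- dawn (time / h: target / %): 1.33: 8.4; 2.00: 10.9; 3.00: 13.5; 5.00: 19.6; 8.00: 21.1; 12.0: 25.0; 20.0: 24.8
- summer (time / h: target / %): 4.00: 12.2; 8.00: 19.1; 10.0: 19.9; 15.0: 23.5; 20.0: 23.7

(scatter of a reading: 1 percentage point)

- what was read earlier has a scatter of 1 percentage point, one standard deviation
- steps that have been proposed: second nucleophile + intermediate -> other capture product; substrate <-> intermediate; first nucleophile + protic impurity -> quenched reagent; intermediate -> decomposed reagent; second nucleophile + target -> over-reaction product; first nucleophile + intermediate -> target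

* the flask with the highest amount of target, in percent of the substrate charged ("all alike" if they lie within 1.5 percentage points) (east / north-west / all alike)
* final target, as a percentage of the substrate charged, in east
* final target, as a percentage of the substrate charged, in north-west

I take each run's first reading over its time as its starting rate, in fraction of the substrate charged per hour. Spring starts at 0.0372 h⁻¹ and dawn at 0.0632 h⁻¹, both with the scatter of a reading. From these I read a clock gain of 0.0441 K⁻¹, written g: the logarithm of the rate ratio per kelvin. The two runs differ in substrate charge as well as in temperature, so g is a reading that carries both; I use it as if a flask hotter by ΔT ran faster by exp(gΔT), charges aside.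

The rate then slows. Over its last 5.00 h, spring makes target at 0.00640 h⁻¹, which is 5.81 times slower than at its start. Dawn changes by −0.2 percentage points from 12.0 h to 20.0 h, and summer by 0.2 points from 15.0 h to 20.0 h, against a scatter of 1 point. A net rate near zero means making and loss of target balance, if the proposed over-reaction step runs. If the making goes on slowing, as spring's net rate did, I expect the net rate to turn negative after that.

East's 30 h equals 22.0 h on dawn's clock, just past dawn's last reading, so I expect about 24.8% there, ignoring the larger substrate charge. North-west's 30 h equals 42.7 h, twice dawn's last time, so I expect it on the falling side, below east.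

The forecast names east, with 28% (25% to 31%) for east and 20% (16% to 24%) for north-west, holding that "The yields plateau rather than fall, so over-reaction looks minor". We part on that point: I expect target to fall with time in north-west.

The flask gives east as highest, with 25.9% in east and 12.1% in north-west.

    second nucleophile + intermediate → other capture product (k = 1.53 L mol⁻¹ h⁻¹, Ea = 88.0 kJ mol⁻¹)
    substrate ⇌ intermediate (K = 0.0190, k = 3.20 h⁻¹, Ea = 95.0 kJ mol⁻¹, ΔH = −48.0 kJ mol⁻¹)
    first nucleophile + protic impurity → quenched reagent (k = 0.526 L mol⁻¹ h⁻¹, Ea = 67.0 kJ mol⁻¹)
    intermediate → decomposed reagent (k = 0.385 h⁻¹, Ea = 123 kJ mol⁻¹)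
    second nucleophile + target → over-reaction product (k = 0.0355 L mol⁻¹ h⁻¹, Ea = 91.0 kJ mol⁻¹)
    first nucleophile + intermediate → target (k = 7.55 L mol⁻¹ h⁻¹, Ea = 85.0 kJ mol⁻¹)
    (constants at 90 °C)

In north-west, target goes from 18.7% after 15.0 h to 12.1% after 30.0 h, while over-reaction product goes from 13.9% to 23.8%; that end stands at 42.7 h on dawn's clock. The neighbour like east but kept at 60 °C reaches 19.3 h on spring's clock, inside spring's rising readings, and holds 28.6% target with 2.17% over-reaction product.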